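Product comes from free catalyst working on substrate while free catalyst pairs off into spent catalyst, so I count what is left of each and not what is made.

    substrate + free catalyst → free catalyst + product (k1 = 100 M⁻¹ s⁻¹)
    2 free catalyst → spent catalyst (k2 = 410 M⁻¹ s⁻¹)
    free catalyst ⇌ dormant form (K3 = 1.2, k3 = 0.26 s⁻¹)

substrate 1.0 M; free catalyst 1.2 mM

- a doubled species enters its step squared and goes two at a time
- a form made of two catalysts counts as two
- charge of substrate (flask): 1.0 M

* the form that holds most of the catalyst when 50% of the substrate are converted (dormant form / free catalyst / spent catalyst)
* its share of the catalyst then
* apparent order in free catalyst when 50% of the substrate are converted (percent change of the rate of making product for one percent more free catalyst charged)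
* factor on the rate of making product when 50% of the substrate are converted if free catalyst is charged twice over

1. Step one is pseudo-first-order in substrate: ln[substrate] falls at k1[free catalyst].

2. I call free catalyst plus dormant form the live pool. Once step three has equilibrated, [free catalyst] is the fraction 0.455 of that pool, so ln(live pool) falls at 820 M⁻¹ s⁻¹ times that fraction times [free catalyst].

3. Both logarithms fall in step with [free catalyst], so time drops out. The fraction of substrate left equals the fraction of the live pool left, raised to the survival exponent, 100 M⁻¹ s⁻¹ over 820 M⁻¹ s⁻¹ and over that fraction: 0.268.

4. At 50% conversion the live pool left is therefore 7.55% of the charge, and spent catalyst holds the other 92.5%.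

5. The exponent contains no charge. A neighbouring flask with free catalyst charged twice over therefore reaches 50% conversion with the same live fraction, which by this rule gives order 1 and factor 2.

6. The rule needs the equilibrium, but the flask starts as free catalyst alone. There pairing removes it at 0.984 s⁻¹, faster than step three relaxes at 0.477 s⁻¹, and in the neighbour the pairing figure is 1.97 s⁻¹. The neighbour pairs faster than this flask at the start, so I expect it to lose more before the rule applies, and I commit to spent catalyst near 92.5% and to an order and factor a little below 1 and 2.

7. The forecast says spent catalyst at 92.8%, order 0.93 and factor 1.86, lower than my rule's factor, and it steps the start by hand since pairing “initially outruns the equilibrium”.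

The flask reaches 50% conversion at 80.2 s with spent catalyst holding 93.8%, apparent order 0.83 and factor 1.74. Its live pool then stands at 6.15% of the charge (3.44% dormant form, 2.71% free catalyst), less than the 7.55% of my reckoning. At 400 s the live pool of this flask is 1.26%, the survival exponent turns that into 31.0% substrate left, and the flask holds 32.4%.

The constants used here are invented; the run is a simulation.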